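(All runs are calculated with made-up constants; scatter was added.)

We have no rate constants for this flask, so we reckon in powers of ten from the readings.

all flasks: G 6.6 mM (held)

| charge | L | E | remark | time |
|---|---|---|---|---|
| autumn | 10 mM | 1 equiv | run made earlier |  |
| midnight | 40 mM | 1 equiv | run made earlier |  |
| noon | 20 mM | 0.50 equiv | run made earlier |  |
| flask | 20 mM | 1.00 equiv |  | 50 min |

| run | time / min | J / % |
|---|---|---|
| autumn | 2.50 | 0 |
| autumn | 4.00 | 0 |
| autumn | 6.00 | 0 |
| autumn | 10.0 | 0 |
| autumn | 20.0 | 5 |
| autumn | 30.0 | 9 |
| midnight | 2.00 | 1 |
| midnight | 6.00 | 0 |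
| midnight | 10.0 | 8 |
| midnight | 15.0 | 13 |
| midnight | 25.0 | 17 |
| midnight | 30.0 | 25 |
| noon | 2.50 | 0 |
| noon | 8.00 | 0 |
| noon | 15.0 | 5 |
| noon | 20.0 | 2 |
| noon | 30.0 | 6 |

(scatter of a reading: 2 percentage points)

* how much J there is at 50 min, in percent of the L charged
* the change that raises the amount of J at 50 min, in percent of the L charged most ("none" if none brings more than 2 percentage points) (Friday's / Monday's / Tuesday's / none)
* amount of J at 50 min, in percent of the L charged, after Tuesday's

- Friday's: doubling the amount of E, all else as stated
- Monday's: doubling the transfer coefficient of G, all else as stated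
- Tuesday's: doubling the saturation concentration of G, all else as stated

1. L of 20 mM stands midway, on a logarithmic scale, between 10 mM and 40 mM. So we take the mean of the logarithms of the autumn and midnight readings at 30.0 min, which puts J in the flask at 15.0% at that time.

2. The midnight run gains 0.943 powers of ten of J per power of ten of time between 15.0 min and 30.0 min. Carried to 50 min, this gives 24.3%.

3. A second way assumes that J depends on charge times time. The flask at 50 min then matches midnight at 25.0 min, which reads 17%.

4. The two ways part, so we test the second. Autumn reads 9% at 30.0 min. Midnight reaches that product between 6.00 min and 10.0 min, and the mean of its readings there is 4.00%, less than autumn. So the match on the product reads low from the midnight run, though these are readings with their scatter, and we keep 24.3%.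

5. The E power is the number of powers of ten of J gained per power of ten of E, at fixed L and time. Noon against step 1 gives 1.32, a reading that carries the scatter. So Friday's should add 36 percentage points. The runs hold G at 6.6 mM, 6.6 mM and 6.6 mM, which gives us no power for Monday's or Tuesday's.

The forecast gives 24%, Friday's, and 38% after Tuesday's: “this is nearly a tie and I pick Friday's tentatively”.

The flask gives 27.7% of J.

    L + E → X (k = 0.0740 M⁻¹ s⁻¹)
    E + D → Q (k = 0.120 M⁻¹ s⁻¹)
    X + Q → J (k = 0.0670 M⁻¹ s⁻¹)
    G ⇌ D, rate k4*(csat - [D]) (kL = 0.0440 s⁻¹)

Friday's gains the most, and Tuesday's gives 30.0%. E is the limiting reagent: at 50.0 min the flask keeps 0.95% of its E and 43% of its L. At 1.13 equiv of E, the E power promises this flask 4.7 points, and the flask moves by 5 points. For Friday's flask it promises 41 points, and that flask gains 39 points.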